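## The problem

Target 19 is an ent-drimane ether of umbelliferone. Drimane numbering is used throughout: ring A = C1–C5 and C10, ring B = C5–C10, C11 = the OCH2 carbon, C12 = the methyl on C8.

- The skeleton is a trans-fused decalin. Ring A carries the C3 ketone beside the C4 gem-dimethyl group; ring B carries the C7=C8 alkene and, on C9, the CH2O–coumarin arm.
- Three contiguous stereocentres are needed (5S, 9R, 10R). C10 is quaternary and lies between the other two, with its methyl anti to H-5 and syn to C11.
- C10 is the natural point of absolute control. Once C10 and C5 are locked in a trans-fused bicycle, the shape of ring B decides the face on which a reagent meets C7, and a C7 substituent can hand its configuration to C9.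
- The C7=C8 alkene is β,γ to C9 and one proton shift from the tetrasubstituted C8=C9 position, so strong acid and strong base are excluded once it is in place.
- The coumarin lactone does not survive hydride, organometallic or hydroxide reagents, so the aryl ether must go on late. The C3 ketone must be masked whenever a strong base or an organolithium is used.
- C11 is primary but flanked by a tertiary and a quaternary carbon, so its etherification is not trivial.
- The feature that opens the key step: C5–C10 and C8–C9 are the two bonds of a Robinson-type annulation between an aldehyde (carbonyl C9, α-carbon C10) and an ethyl enone (β-carbon C5, carbonyl C7, α'-carbon C8). The C3 carbonyl and the hydrogen-free C4 can sit as bystanders in a C1–C4 tether, so both partners fit into one open chain, 9.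
- The price is an oxygen on C7 that the target lacks; it is used as the handle that delivers C11 to C9.

## Retrosynthesis

**19 ⇒ 18 ⇒ 16 + 17.** The last operations are unmasking of C3 (18 → 19) and formation of the C11–O aryl bond (16 + 17 → 18). Attaching the coumarin earlier is ruled out, because the lactone of 17 would meet a hydride and an organolithium. The cut leaves the terpenoid alcohol 16 and commercial 17. The forward reaction must etherify a β-branched primary alcohol under neutral conditions, without eliminating toward a diene and without moving the C7=C8 alkene.

**16 ⇒ 14 ⇒ 13.** The C9–C11 bond is cut as a [2,3]-sigmatropic shift of a stannylmethyl ether on the C7 oxygen. Conjugate addition of a one-carbon nucleophile to enone 12 is the neighbouring option, but it would enter C9 anti to the C10 methyl (the wrong epimer) and leave a C7 ketone to be removed regioselectively. The sigmatropic cut places the alkene at C7=C8 by mechanism and makes C9 a copy of C7. The precursor 13 has one carbon less, and its only extra stereocentre is set by a simple reduction. The forward reaction must be suprafacial on the face syn to the C10 methyl, which requires the 7R carbinol.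

**13 ⇒ 12 ⇒ 11.** These are functional-group changes only: 1,2-reduction of the enone and masking of C3 as a dioxolane. They ask for two selectivities. The saturated C3 ketone must react with the diol ahead of the conjugated C7 ketone. Hydride must then reach C7 axially, from the face of H-5, so that the hydroxyl ends pseudoequatorial and syn to the C10 methyl.

**11 ⇒ 9 (key cut).** C5–C10 and C8=C9 are cut together. Cutting only C8=C9 would stop at the ring A keto aldehyde 10, whose two stereocentres would still have to be made. The double cut removes both rings and both ring-fusion stereocentres and leaves an acyclic trione whose single stereocentre does not matter. The forward reaction asks a chiral amine catalyst to choose the face of a tetrasubstituted enamine carbon (C10), to join it to a neopentyl β-carbon (C5) through a chair transition state that gives the trans relation, and then to condense C8 with C9.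

**9 ⇒ 7 + 8.** The C1–C10 bond is cut as a conjugate addition of propanal 8 to the vinyl ketone of 7. Building the same 5-oxo aldehyde by chain extension of an ester would need protecting-group and redox steps; this cut uses an established amine-catalysed aldehyde/vinyl ketone addition instead. The forward reaction must attack only the unsubstituted vinyl ketone, not the hindered ethyl enone, and the catalyst must leave the α-branched product 9 alone.

**7 ⇒ 6 ⇒ 4 + 5.** The C2–C3 bond is cut as addition of vinyl Grignard 5 to aldehyde 4, followed by oxidation of carbinol 6. The forward addition must prefer the aldehyde over the conjugated ketone of 4.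

**4 ⇒ 3 ⇒ 1 + 2.** The C5=C6 alkene is cut as a Wittig reaction of hydroxy aldehyde 1 with the stabilised ylide 2, followed by oxidation of the primary alcohol of 3. The C4 quaternary carbon is bought with 1, and the E geometry comes from the ylide.

## Roads not taken

**Alternative 1:** Ring B by a Diels–Alder reaction across C7–C8 and C9–C10.
- Cut and key step: the ring A diene 7-ethenyl-6,6,8-trimethyl-1,4-dioxaspiro[4.5]dec-7-ene A1 reacts with but-2-ynal A2 under a Brønsted-acid-assisted chiral boron Lewis acid. The product is the 1,4-cyclohexadiene aldehyde A3, the C3 ketal of ent-drima-5,8-dien-11-al.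
- Merits: the route is convergent. After the key step all fifteen skeletal carbons are present, with C11 already on C9. The chosen plan needs steps 9 and 10 for that carbon; here the alternative is better.
- Weak points: the diene terminus C10 is fully substituted, and the vinyl group sits between the C4 gem-dimethyl group and the C10 methyl, so the reactive s-cis conformer is disfavoured. The new C9–C10 bond joins two carbons without hydrogen. The diene and the ketal are exposed to a strong boron Lewis acid.
- Only C10 is set. C5 must come from reduction of the C5=C6 alkene between two quaternary carbons with an enal present. C9 must come from deconjugation of the C8=C9 enal with kinetic protonation. A1 also needs its own multistep synthesis.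
- Comparison: the chosen plan sets C5 and C10 in one step and relays C9 by a stereospecific shift. It pays for this with the later introduction of C11.

**Alternative 2:** Ring A by a Diels–Alder reaction across C1–C10 and C4–C5.
- Cut and key step: the aminosiloxy diene (E)-3-(tert-butyldimethylsilyloxy)-N,N-dimethylbuta-1,3-dien-1-amine A4 adds to (E)-2-methylhept-2-en-5-ynal A5 under (salen)CrSbF6 (trivalent chromium). Acidic work-up expels dimethylamine and gives the enone aldehyde A6.
- Merits: this catalyst class is established for formyl-bearing quaternary centres from α-substituted acroleins. The trans relation of C5 and C10 follows stereospecifically from the E geometry of A5. In that respect it is more secure than the chosen plan, which has only a chair transition-state preference to set against it.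
- Weak points: A5 carries a β-substituent as well, which lowers dienophile reactivity below what the precedent covers. A6 lacks both C4 methyl groups; they would need two alkylations next to C5 after saturation of C1=C2, with the aldehyde protected. Ring B is still open and C11 is missing.
- Comparison: closing ring B by joining the C9 aldehyde to alkyne carbon C8 would at best reach an analogue of 11 and then need the same endgame as steps 7–12. The chosen plan has C3 and C4 in final form from the start and reaches 11 in six steps.

**Alternative 3:** Ring B by allylic dearomatisation of a phenol, cutting C9–C10 alone.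
- Cut and key step: the phenol 2,4-dimethyl-3-[(2Z)-3-(oxiran-2-yl)but-2-en-1-yl]phenol A7 is ionised by Pd2(dba)3 (zerovalent palladium) with a chiral bis(diphenylphosphinobenzoyl)diaminocyclohexane ligand. This gives a C7–C8–C9 allyl complex, and the para carbon C10 attacks C9. The product is the cross-conjugated dienone A8, with C7=C8 and the free C11 alcohol in place.
- Merits: this is the most direct road. A8 has ring B exactly as in the target, and C9 and C10 are set together. What remains is ring A work (saturation of C1=C2, reductive methylation at C4 that also sets C5) and the etherification. That is no longer than steps 7–12 and avoids organotin chemistry; here the alternative is as good or better.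
- Weak points: C4, ortho to the hydroxyl, is as close to the allyl terminus as C10 and is also methyl-substituted, so ortho and para attack both give six-membered rings. The allyl complex must take the geometry that puts C7=C8 cis inside the ring. The C9/C10 relation depends on equilibration of the allyl diastereomers formed from a racemic epoxide. The later dissolving-metal methylation must spare the C7=C8 alkene. A7 is a tetrasubstituted arene with a geometrically defined alkenyl epoxide and needs a long preparation.
- Comparison: the chosen plan sets against this a five-step acyclic precursor, bond connectivity fixed by ring size alone, and C3/C4 functionality that needs no later adjustment.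

Key step: step 6

Remark: the sense of induction of 9-amino-9-deoxy-epi-cinchona catalysts on an α,α-dialkyl aldehyde of this kind is not established; in step 6 whichever pseudoenantiomer favours the (4aS,8aS) series is taken.

Remark: 9 is used as whatever mixture of C2 configurations step 5 delivers, because this centre is erased in the enamine of step 6; it is written without a descriptor.

## Route

Step 1
Reactants: 1 3-hydroxy-2,2-dimethylpropanal (hydroxypivaldehyde); 2 1-(triphenyl-λ5-phosphanylidene)butan-2-one
Product: 3 (E)-7-hydroxy-6,6-dimethylhept-4-en-3-one
Conditions: toluene, 90 °C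
Reagents that add atoms: none
Why: Wittig olefination with a ketone-stabilised ylide; the hemiacetal dimer of 1 reverts to the monomer on heating, the free hydroxyl does not interfere, and the stabilised ylide should give the E-enone (C5=C6).

Step 2
Reactants: 3
Product: 4 (E)-2,2-dimethyl-5-oxohept-3-enal
Conditions: Dess–Martin periodinane, CH2Cl2, 0 → 25 °C
Reagents that add atoms: none
Why: Dess–Martin oxidation of a primary alcohol; the new aldehyde has no α-hydrogen, so it can neither enolise nor move the alkene, and the enone is inert to the oxidant.

Step 3
Reactants: 4; 5 vinylmagnesium bromide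
Product: 6 (E)-7-hydroxy-6,6-dimethylnona-4,8-dien-3-one (racemic)
Conditions: CH2=CHMgBr (1.05 equiv), THF, −78 °C; aq. NH4Cl
Reagents that add atoms: none
Why: Grignard 1,2-addition; the aldehyde is markedly more electrophilic than the conjugated ethyl ketone, so one equivalent at low temperature should add at C3 only; the racemic carbinol centre is removed in step 4.

Step 4
Reactants: 6
Product: 7 (E)-4,4-dimethylnona-1,5-diene-3,7-dione
Conditions: Dess–Martin periodinane, CH2Cl2, 0 → 25 °C
Reagents that add atoms: none
Why: Dess–Martin oxidation of a secondary allylic alcohol; neutral conditions avoid conjugate addition to the vinyl ketone formed, which is used without storage.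

Step 5
Reactants: 7; 8 propanal
Product: 9 (E)-2,6,6-trimethyl-5,9-dioxoundec-7-enal
Conditions: 8 (3 equiv), (S)-2-(methoxydiphenylmethyl)pyrrolidine (5 mol %), ethyl 3,4-dihydroxybenzoate (20 mol %), neat, 4 °C
Reagents that add atoms: none
Why: Amine-catalysed (enamine) Michael addition of a linear aldehyde to a vinyl ketone, forming C1–C10; only the β-unsubstituted vinyl ketone is reactive enough, the neopentyl-flanked ethyl enone is not, and the hindered secondary amine does not form an enamine from the α-branched product, so 9 should accumulate; the new centre is of no consequence.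

Step 6
Reactants: 9
Product: 11 (4aS,8aS)-1,1,4a,6-tetramethyl-1,3,4,4a,8,8a-hexahydronaphthalene-2,7-dione, via Michael adduct 10 (not isolated)
Conditions: 9-amino-9-deoxy-epi-quinidine or 9-amino-9-deoxy-epi-quinine (20 mol %; pseudoenantiomer chosen for (4aS,8aS)-11), CF3CO2H (40 mol %), toluene, 40 °C
Reagents that add atoms: none
Why: Proposed new method: the primary amine condenses with the aldehyde of 9 and the imine tautomerises to the secondary enamine, which erases the old C10 centre; the enamine carbon C10 then adds to the enone β-carbon C5, which is activated by hydrogen bonding to the protonated quinuclidine, and hydrolysis gives 10. The catalyst next forms the enamine of the ethyl ketone, whose carbon C8 attacks the C9 aldehyde, and loss of water gives the C8=C9 enone 11 and makes the sequence irreversible. The closest known reaction types are the amine-catalysed Michael–aldol annulation of α-branched aldehydes with vinyl ketones and the amine-catalysed intramolecular Michael addition of unbranched aldehydes to enones; new here is a tetrasubstituted enamine carbon meeting a neopentyl β-carbon within one chain, followed directly by the condensation. Ring A closes by a 6-(enolexo)-exo-trig Michael addition and ring B by a 6-(enolendo)-exo-trig aldol condensation. C10 is set by the catalyst, which shields one face of the enamine. C5 is set relative to C10 by a chair transition state in which the E-enone arm and the catalyst-bearing enamine arm are both equatorial and the small methyl group takes the axial site, which puts the formyl group trans to the oxobutyl chain and so gives the trans ring fusion. The step needs chemoselectivity among three carbonyl groups, and the substrate secures it: only the aldehyde condenses readily with the amine, C4 bears no hydrogen so the enone cannot deconjugate, the gem-dimethyl ketone tether favours closure, and ring size leaves C8–C9 as the only feasible condensation, since attack of C6 or C2 on C9 would give four-membered rings.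

Step 7
Reactants: 11
Product: 12 (4a'S,8a'S)-1',1',4a',6'-tetramethyl-3',4',4a',8a'-tetrahydro-1'H-spiro[1,3-dioxolane-2,2'-naphthalen]-7'(8'H)-one
Conditions: ethylene glycol (excess), p-TsOH·H2O (cat.), 4 Å molecular sieves, 25 °C
Reagents that add atoms: ethylene glycol, OCCO
Why: Acid-catalysed ketalisation; a saturated ketone next to a quaternary carbon is known to react with the diol ahead of a conjugated ketone in bicyclic enediones of this type, and the enone has no γ-hydrogen, so it cannot deconjugate.

Step 8
Reactants: 12
Product: 13 (4a'S,7'R,8a'S)-1',1',4a',6'-tetramethyl-3',4',4a',7',8',8a'-hexahydro-1'H-spiro[1,3-dioxolane-2,2'-naphthalen]-7'-ol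
Conditions: NaBH4, CeCl3·7H2O, MeOH, −78 → 0 °C
Reagents that add atoms: none
Why: Luche 1,2-reduction of the enone; hydride should add axially at C7 from the face of H-5, as with trans-fused 1-en-3-one steroids, giving the pseudoequatorial 7R alcohol syn to the C10 methyl.

Step 9
Reactants: 13
Product: 14 tributyl({[(4a'S,7'R,8a'S)-1',1',4a',6'-tetramethyl-3',4',4a',7',8',8a'-hexahydro-1'H-spiro[1,3-dioxolane-2,2'-naphthalen]-7'-yl]oxy}methyl)stannane
Conditions: KH, Bu3SnCH2I, THF, 0 → 25 °C
Reagents that add atoms: tributyl(iodomethyl)stannane, CCCC[Sn](CCCC)(CCCC)CI
Why: Williamson etherification of the potassium alkoxide with a primary iodide; the C7 configuration is untouched and the ketal protects C3 from the base.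

Step 10
Reactants: 14
Product: 16 [(4a'R,5'R,8a'S)-1',1',4a',6'-tetramethyl-3',4',4a',5',8',8a'-hexahydro-1'H-spiro[1,3-dioxolane-2,2'-naphthalen]-5'-yl]methanol, via lithiomethyl ether 15 (not isolated)
Conditions: n-BuLi, THF, −78 → −20 °C; aq. NH4Cl
Reagents that add atoms: none
Why: Wittig–Still [2,3]-sigmatropic rearrangement; tin–lithium exchange gives the α-alkoxy organolithium 15, which shifts suprafacially across C7–C8–C9, so C11 should arrive at C9 on the face that carried the C7 oxygen (syn to the C10 methyl, 9R) and the alkene moves to C7=C8 by mechanism.

Step 11
Reactants: 16; 17 umbelliferone (7-hydroxy-2H-chromen-2-one)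
Product: 18 7-{[(4a'R,5'R,8a'S)-1',1',4a',6'-tetramethyl-3',4',4a',5',8',8a'-hexahydro-1'H-spiro[1,3-dioxolane-2,2'-naphthalen]-5'-yl]methoxy}-2H-chromen-2-one
Conditions: PPh3, DIAD, THF, 0 → 25 °C
Reagents that add atoms: none
Why: Mitsunobu etherification of a primary alcohol with a phenol of pKa about 8; C11 is not stereogenic, and the neutral conditions spare the lactone, the ketal and the β,γ-alkene.

Step 12
Reactants: 18
Product: 19 7-{[(1R,4aS,8aR)-2,5,5,8a-tetramethyl-6-oxo-1,4,4a,5,6,7,8,8a-octahydronaphthalen-1-yl]methoxy}-2H-chromen-2-one (CNP0262399.1)
Conditions: 1 M aq. HCl, THF, 25 °C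
Reagents that add atoms: water, O
Why: Acid-catalysed ketal hydrolysis; relief of strain next to the C4 quaternary carbon speeds cleavage, and dilute acid at room temperature is not expected to move the C7=C8 alkene or to touch the aryl ether and lactone.

## Compound list

1 | 3-hydroxy-2,2-dimethylpropanal | CC(C)(CO)C=O | starting material
2 | 1-(triphenyl-λ5-phosphanylidene)butan-2-one | CCC(=O)C=P(c1ccccc1)(c1ccccc1)c1ccccc1 | starting material
3 | (E)-7-hydroxy-6,6-dimethylhept-4-en-3-one | CCC(=O)/C=C/C(C)(C)CO | intermediate
4 | (E)-2,2-dimethyl-5-oxohept-3-enal | CCC(=O)/C=C/C(C)(C)C=O | intermediate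
5 | vinylmagnesium bromide | C=C[Mg]Br | starting material
6 | (E)-7-hydroxy-6,6-dimethylnona-4,8-dien-3-one (racemic) | CCC(=O)/C=C/C(C)(C)C(O)C=C | intermediate
7 | (E)-4,4-dimethylnona-1,5-diene-3,7-dione | CCC(=O)/C=C/C(C)(C)C(=O)C=C | intermediate
8 | propanal | CCC=O | starting material
9 | (E)-2,6,6-trimethyl-5,9-dioxoundec-7-enal (C2 unassigned) | CCC(=O)/C=C/C(C)(C)C(=O)CCC(C)C=O | intermediate
10 | (1R,2S)-1,3,3-trimethyl-4-oxo-2-(2-oxobutyl)cyclohexane-1-carbaldehyde | O=C[C@]1(C)CCC(=O)C(C)(C)[C@H]1CC(=O)CC | intermediate
11 | (4aS,8aS)-1,1,4a,6-tetramethyl-1,3,4,4a,8,8a-hexahydronaphthalene-2,7-dione | CC1=C[C@]2(C)CCC(=O)C(C)(C)[C@H]2CC1=O | intermediate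
12 | (4a'S,8a'S)-1',1',4a',6'-tetramethyl-3',4',4a',8a'-tetrahydro-1'H-spiro[1,3-dioxolane-2,2'-naphthalen]-7'(8'H)-one | CC1=C[C@]2(C)CCC3(OCCO3)C(C)(C)[C@H]2CC1=O | intermediate
13 | (4a'S,7'R,8a'S)-1',1',4a',6'-tetramethyl-3',4',4a',7',8',8a'-hexahydro-1'H-spiro[1,3-dioxolane-2,2'-naphthalen]-7'-ol | CC1=C[C@]2(C)CCC3(OCCO3)C(C)(C)[C@H]2C[C@H]1O | intermediate
14 | tributyl({[(4a'S,7'R,8a'S)-1',1',4a',6'-tetramethyl-3',4',4a',7',8',8a'-hexahydro-1'H-spiro[1,3-dioxolane-2,2'-naphthalen]-7'-yl]oxy}methyl)stannane | CC1=C[C@]2(C)CCC3(OCCO3)C(C)(C)[C@H]2C[C@H]1OC[Sn](CCCC)(CCCC)CCCC | intermediate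
15 | {[(4a'S,7'R,8a'S)-1',1',4a',6'-tetramethyl-3',4',4a',7',8',8a'-hexahydro-1'H-spiro[1,3-dioxolane-2,2'-naphthalen]-7'-yl]oxy}methyllithium | CC1=C[C@]2(C)CCC3(OCCO3)C(C)(C)[C@H]2C[C@H]1OC[Li] | intermediate
16 | [(4a'R,5'R,8a'S)-1',1',4a',6'-tetramethyl-3',4',4a',5',8',8a'-hexahydro-1'H-spiro[1,3-dioxolane-2,2'-naphthalen]-5'-yl]methanol | CC1=CC[C@@H]2C(C)(C)C3(OCCO3)CC[C@@]2(C)[C@@H]1CO | intermediate
17 | umbelliferone (7-hydroxy-2H-chromen-2-one) | Oc1ccc2ccc(=O)oc2c1 | starting material
18 | 7-{[(4a'R,5'R,8a'S)-1',1',4a',6'-tetramethyl-3',4',4a',5',8',8a'-hexahydro-1'H-spiro[1,3-dioxolane-2,2'-naphthalen]-5'-yl]methoxy}-2H-chromen-2-one | CC1=CC[C@@H]2C(C)(C)C3(OCCO3)CC[C@@]2(C)[C@@H]1COc1ccc2ccc(=O)oc2c1 | intermediate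
19 | 7-{[(1R,4aS,8aR)-2,5,5,8a-tetramethyl-6-oxo-1,4,4a,5,6,7,8,8a-octahydronaphthalen-1-yl]methoxy}-2H-chromen-2-one | CC1=CC[C@@H]2C(C)(C)C(=O)CC[C@@]2(C)[C@@H]1COc1ccc2ccc(=O)oc2c1 | target

## Step count and least certain steps

Total step count: 12. Longest linear sequence: 12 steps (1 → 19).

**Step 6 (key step, proposed new method).**
- What may go wrong: the C–C bond between a fully substituted enamine carbon and a neopentyl β-carbon may fail to form. The catalyst may be sequestered by condensation with both carbonyl groups of the 1,5-keto aldehyde. Enantioselectivity may erode if the two enamine geometries react at similar rates. The trans selectivity may be lost if the Michael step becomes reversible and the adduct with an axial formyl group builds up.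
- Fallback (known chemistry, a stoichiometric chiral amine in place of the catalyst; it sets out from 9 and comes back at 11): condensation of 9 with 1-phenylethylamine (MgSO4, CH2Cl2) gives the aldimine (E)-2,6,6-trimethyl-1-[(1-phenylethyl)imino]undec-7-ene-5,9-dione F1. On warming in THF its secondary-enamine tautomer should add to the enone in the intramolecular aza-ene manner established for chiral imines of α-branched carbonyl compounds. This gives the cyclised aldimine (3S,4R)-2,2,4-trimethyl-3-(2-oxobutyl)-4-{[(1-phenylethyl)imino]methyl}cyclohexan-1-one F2. Aqueous acetic acid then releases 10, now isolated, and KOH in methanol closes ring B to 11. The enantiomer of the amine is chosen once the sense of induction is known.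

**Step 10 (Wittig–Still rearrangement).**
- What may go wrong: the pseudoequatorial C7–O bond of the rigid trans-fused ring is poorly aligned with the alkene π system. The [2,3] shift may then be slow enough for the [1,2] shift and simple protonation of the carbanion to compete.
- Fallback (sets out from 13 and comes back at 16): Mitsunobu esterification of 13 with picolinic acid (PPh3, DIAD) inverts C7 and gives the pseudoaxial ester (4a'S,7'S,8a'S)-1',1',4a',6'-tetramethyl-3',4',4a',7',8',8a'-hexahydro-1'H-spiro[1,3-dioxolane-2,2'-naphthalen]-7'-yl pyridine-2-carboxylate F3. Copper-mediated anti-SN2' substitution with (i-PrO)Me2SiCH2MgCl and CuBr·SMe2 should then place the silylmethyl group on C9 from the face syn to the C10 methyl. This gives isopropoxydimethyl{[(4a'R,5'R,8a'S)-1',1',4a',6'-tetramethyl-3',4',4a',5',8',8a'-hexahydro-1'H-spiro[1,3-dioxolane-2,2'-naphthalen]-5'-yl]methyl}silane F4. Tamao–Fleming oxidation (H2O2, KF, KHCO3, THF/MeOH) gives 16.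

**Step 11 (Mitsunobu etherification).**
- What may go wrong: displacement at the β-branched C11 may be slow, and elimination of the activated alcohol toward the diene conjugated with C7=C8 may take over.
- Fallback (sets out from 16 and comes back at 18): the aryl–oxygen bond is formed instead of the alkyl–oxygen bond. Palladium-catalysed C–O coupling of 16 with commercial 7-bromo-2H-chromen-2-one (Pd2(dba)3 (zerovalent palladium), a bulky di-tert-butyl biaryl phosphine, Cs2CO3, toluene, 80 °C) needs no substitution at C11.

**Step 3 (vinyl addition).**
- What may go wrong: competing 1,2-addition to the enone carbonyl, or double addition, if the two carbonyl groups are not distinguished well enough.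
- Fallback (sets out from 1 and comes back at 6): the order is reversed so that the Grignard reagent never meets an enone. Addition of CH2=CHMgBr (2.2 equiv) to 1 gives 2,2-dimethylpent-4-ene-1,3-diol F5. Oxoammonium oxidation (TEMPO cat., PhI(OAc)2) selective for the primary alcohol gives 3-hydroxy-2,2-dimethylpent-4-enal F6. Wittig reaction of F6 with 2 gives 6.

## Further compounds

F1 | step 6 | (E)-2,6,6-trimethyl-1-[(1-phenylethyl)imino]undec-7-ene-5,9-dione (hand of the amine not drawn here or in F2) | CC(/N=C/C(C)CCC(=O)C(C)(C)/C=C/C(=O)CC)c1ccccc1
F2 | step 6 | (3S,4R)-2,2,4-trimethyl-3-(2-oxobutyl)-4-{[(1-phenylethyl)imino]methyl}cyclohexan-1-one | CC(/N=C/[C@]1(C)CCC(=O)C(C)(C)[C@H]1CC(=O)CC)c1ccccc1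
F3 | step 10 | (4a'S,7'S,8a'S)-1',1',4a',6'-tetramethyl-3',4',4a',7',8',8a'-hexahydro-1'H-spiro[1,3-dioxolane-2,2'-naphthalen]-7'-yl pyridine-2-carboxylate | CC1=C[C@]2(C)CCC3(OCCO3)C(C)(C)[C@H]2C[C@@H]1OC(=O)c1ccccn1
F4 | step 10 | isopropoxydimethyl{[(4a'R,5'R,8a'S)-1',1',4a',6'-tetramethyl-3',4',4a',5',8',8a'-hexahydro-1'H-spiro[1,3-dioxolane-2,2'-naphthalen]-5'-yl]methyl}silane | CC1=CC[C@@H]2C(C)(C)C3(OCCO3)CC[C@@]2(C)[C@@H]1C[Si](C)(C)OC(C)C
F0 | step 11 | none | none
F5 | step 3 | 2,2-dimethylpent-4-ene-1,3-diol | C=CC(O)C(C)(C)CO
F6 | step 3 | 3-hydroxy-2,2-dimethylpent-4-enal | C=CC(O)C(C)(C)C=O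
A1 | alternative 1 | 7-ethenyl-6,6,8-trimethyl-1,4-dioxaspiro[4.5]dec-7-ene | C=CC1=C(C)CCC2(OCCO2)C1(C)C
A2 | alternative 1 | but-2-ynal | CC#CC=O
A3 | alternative 1 | (4a'R)-1',1',4a',6'-tetramethyl-3',4',4a',7'-tetrahydro-1'H-spiro[1,3-dioxolane-2,2'-naphthalene]-5'-carbaldehyde (C3 ketal of ent-drima-5,8-dien-11-al) | CC1=C(C=O)[C@]2(C)CCC3(OCCO3)C(C)(C)C2=CC1
A4 | alternative 2 | (E)-3-(tert-butyldimethylsilyloxy)-N,N-dimethylbuta-1,3-dien-1-amine | CN(C)/C=C/C(=C)O[Si](C)(C)C(C)(C)C
A5 | alternative 2 | (E)-2-methylhept-2-en-5-ynal | CC#CC/C=C(\C)C=O
A6 | alternative 2 | (1S,6R)-6-(but-2-yn-1-yl)-1-methyl-4-oxocyclohex-2-ene-1-carbaldehyde | O=C[C@]1(C)C=CC(=O)C[C@H]1CC#CC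
A7 | alternative 3 | 2,4-dimethyl-3-[(2Z)-3-(oxiran-2-yl)but-2-en-1-yl]phenol | Cc1ccc(O)c(C)c1C/C=C(/C)C1CO1
A8 | alternative 3 | (4aS,5R)-5-(hydroxymethyl)-1,4a,6-trimethyl-5,8-dihydronaphthalen-2(4aH)-one | CC1=CCC2=C(C)C(=O)C=C[C@@]2(C)[C@@H]1CO
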